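## Structural features

The target is an isoflavone: a 5,7-dihydroxy-4H-chromen-4-one (benzo ring A fused to pyranone ring C) joined through the C3–C1' bond to ring B. Ring B is a pentasubstituted benzene that carries, in sequence, a hydroxyl on C2', a 3-hydroxy-3-methylbutyl chain on C3', a hydroxyl on C4', a methoxyl on C5' and its only hydrogen on C6'. There is no stereocentre and no stereogenic double bond, so no stereocentres stand next to each other; the problem is regiocontrol and telling three ring-B oxygens apart. The fragile points are these: the tertiary alcohol lies on a chain flanked by two phenols and under acid can ionise and close a 2,2-dimethylchroman on O2' or O4', or lose water; C2 of ring C is electrophilic, so the pyranone opens with hydroxide or secondary amines; C2=C3 can be over-reduced; and the electron-rich ring B can be oxidised to a quinone. The real difficulty is ring B: five contiguous substituents, a carbon chain wedged between two oxygens, and one oxygen of three that must be a methyl ether. The key step uses the C2'–OH group para to C5'–OMe, with the chromonyl group on C1' and hydrogen on C6'. This is the hydroquinone monomethyl ether that arises when a methoxycarbene carbon (C5'), two alkenyl carbons (C4', C3'), one CO (C2') and the two carbons of a terminal alkyne (C1', C6') are joined. Both benzannulation partners and the benzannulation product were checked atom by atom against this mapping and need no correction; the (Z) descriptor of the carbene complex means that the chain lies trans to the carbene carbon.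

## Logic of the disconnections

21 back to 20 and 19. The two O–CH2Ph bonds on ring A are cut first, then the O–CH2OCH3 bond on O4' and the O–Si bond of the side chain. These groups are needed only to carry phenols and the tertiary alcohol through organolithium and chromium chemistry. Nothing is gained in skeleton, but the forward steps must be mild: the acetal and silyl ether must fall to acid too weak to ionise the tertiary alcohol, and the hydrogenolysis must stop before C2=C3 is touched.

19 back to 10 and 17 (through 18). The three ring-B bonds C5'–C6', C1'–C2' and C2'–C3' are cut. This is the only cut that delivers all five ring-B substituents, already differentiated, onto a finished chromone in one operation, and it divides the molecule into two fragments of similar size. The forward step demands that the terminal alkyne insert with its CH carbon bonded to the carbene carbon, and that CO insertion and six-electron ring closure outrun other fates of the vinylcarbene.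

10 back to 6 and 7 (through 8 and 9). The bond between the carbene carbon and C2 of the heptenylidene chain is cut, together with the O–CH3 bond. This is the standard assembly of an alkoxycarbene complex from an organolithium, a metal carbonyl and a methylating agent, and it reduces the organometallic partner to a simple enol ether. The forward step needs lithiation at the vinylic carbon that bears oxygen and retention of the alkene geometry.

6 back to 5, then to 2 and 3 (through 4), and 2 back to 1. The O–Si bond is cut, then the C3–C4 bond of the hexenol chain, then the O–CH2OCH3 bond. The C3–C4 cut joins a three-carbon alkoxyallyl unit to a four-carbon epoxide, brings in the tertiary alcohol at its final oxidation level and fixes the cis enol ether geometry through chelation. It replaces a longer lactone–aldehyde–enol ether sequence. The forward step demands attack through the allyl carbon remote from oxygen and at the CH2 of the epoxide.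

17 back to 16, then to 14 and 15. The C–Si bond is cut, then the C3–C(sp) bond. A cross-coupling of a 3-halochromone with a silyl-capped acetylene avoids handling acetylene and a double coupling. The forward steps must use a base and a fluoride source that do not add to C2 of ring C.

14 back to 13, 12 and 11. The O1–C2 and C3–I bonds are cut together, then the bond between the acetyl carbon and the future C2, then two O–CH2Ph bonds. Ring C is thus built on a commercial acetophenone with the halogen placed during ring closure. The forward sequence demands that only two of the three hydroxyls of 11 are alkylated, leaving the chelated one for ring closure.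

## Other disconnections considered

Alternative 1: The cut is the C2=C3 double bond of ring C.
- Forward key step: the keto-stabilised phosphorane 3,5-bis(benzyloxy)-2-[2-aryl-2-(triphenylphosphoranylidene)acetyl]phenyl formate A2 has its ylide carbon (future C3) already bonded to ring B and a formate ester on the ortho oxygen of ring A. Intramolecular Wittig olefination of the formate carbonyl, with loss of Ph3PO, would give the tetra-O-benzyl O-triethylsilyl isoflavone A1.
- In its favour: the closure is a single ionic event with no regiochemical question and needs no transition metal. A1 carries only benzyl and silyl groups, so its deprotection needs no acetal cleavage; on that point it is better than the chosen plan.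
- Against it: an ester is a poor Wittig acceptor, the ylide carbon is fully substituted and stabilised by both the acyl group and ring B, and it sits between two ortho-substituted arenes. An aryl formate is also prone to hydrolysis and acyl transfer. Above all, A2 can only be made after ring B exists as a complete pentasubstituted arene, which is the hard part of the target.
- Comparison: on structure, it forms one bond of the easy ring and leaves ring B to classical aromatic substitution, whereas the chosen step forms three bonds of ring B. On mechanism, the Wittig closure has fewer side paths than a chromium cascade and is the equal or the better there. On step economy, the chosen plan should be clearly shorter.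

Alternative 2: The cut is C7–C8 of ring A, with ring C present from the start as a 4-pyranone.
- Forward key step: the pyranone ketoester A4 would be deprotonated at its 2-methyl group (future C8). The carbanion would attack the ester at the end of the neighbouring ketoester arm (future C7) in an intramolecular Claisen condensation, and enolisation would give the 5,7-dihydroxy ring A of A3.
- In its favour: it is a polyketide-like aromatisation with a strong driving force and uses only a cheap base. Ring A appears with free hydroxyls, so ring A needs no protection and deprotection; on that point it is better than the chosen plan.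
- Against it: the methylene between ketone and ester in A4 is far more acidic than the pyranone methyl, so the step must run on a polyanion. The pyranone, unsubstituted next to oxygen, is open to ring opening by the same base. A4 is a densely substituted pyranone that again presupposes a finished ring B.
- Comparison: on structure, the key step is spent on ring A, which a phloroglucinol derivative provides at no cost. On mechanism, it is metal-free and so the equal or the better in reagent simplicity, but it has a real site-selectivity problem in the deprotonation. On step economy, it should be the longer route.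

Alternative 3: The cuts are O1–C8a and C4–C4a.
- Forward key step: CsF would release 3,5-bis(benzyloxy)benzyne from the silylaryl triflate A6. The enolate oxygen of the 2-aryl-3-hydroxyacrylate A7 would add to it, and the aryl anion would acylate on the ester, closing ring C to give the tetra-O-benzyl O-silyl isoflavone A5.
- In its favour: it is as convergent as the chosen plan and forms two bonds and one ring at ambient temperature. The alkoxy group next to the aryne directs the nucleophile to the remote carbon and places the anion where acylation must occur, so the ring-A regiochemistry is inherent. The deprotection again avoids an acetal, which is a point in its favour.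
- Against it: enolates of this type usually attack arynes through carbon, giving C-arylation or formal insertion into a C–C bond. Proton transfer can quench the aryl anion before acylation. A6 needs several steps and A7 needs the complete ring B.
- Comparison: on structure, it joins two finished halves but does nothing for ring B. On mechanism, the oxygen-versus-carbon selectivity is less secure than the steric regiocontrol of a terminal alkyne in the chosen step. On step economy, the need to make ring B separately should make it longer.

Key step: step 10

Remark on notation: the arene–Cr(CO)3 complex 18 is written in SMILES as the arene and the Cr(CO)3 fragment joined by a dot, and carbonyl ligands are written M=C=O.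

## Route

Step 1
Reactants: 1 prop-2-en-1-ol (allyl alcohol)
Product: 2 3-(methoxymethoxy)prop-1-ene
Conditions: CH3OCH2Cl, iPr2NEt, CH2Cl2, 0 °C → rt; distillation
Reagents that add atoms: chloromethyl methyl ether, COCCl
Why: O-alkylation of a primary alcohol with an α-chloro ether under amine base (acetal protection); nothing else in the molecule can react.

Step 2
Reactants: 2 3-(methoxymethoxy)prop-1-ene; 3 2,2-dimethyloxirane
Product: 5 (5Z)-6-(methoxymethoxy)-2-methylhex-5-en-2-ol, via 1-(methoxymethoxy)allyllithium 4 (not isolated)
Conditions: s-BuLi, THF, −78 °C; then 3, −78 → −30 °C; H2O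
Reagents that add atoms: none
Why: Allylic deprotonation next to oxygen gives the oxygen-chelated, cis-configured 1-alkoxyallyllithium, which SN2 electrophiles alkylate at the carbon remote from oxygen (γ-alkylation of a heteroatom-substituted allyl anion). Attack on the unhindered CH2 of the epoxide should give the δ-hydroxy enol ether, with the (Z) geometry fixed by the internal Li–O chelate.

Step 3
Reactants: 5 (5Z)-6-(methoxymethoxy)-2-methylhex-5-en-2-ol
Product: 6 triethyl{[(5Z)-6-(methoxymethoxy)-2-methylhex-5-en-2-yl]oxy}silane
Conditions: Et3SiCl, imidazole, DMAP (cat.), DMF, rt → 40 °C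
Reagents that add atoms: chlorotriethylsilane, CC[Si](Cl)(CC)CC
Why: Silylation of a tertiary alcohol under basic conditions that leave the acid-labile enol ether and acetal alone; a silyl triflate is avoided because with amine bases it cleaves methoxymethyl acetals.

Step 4
Reactants: 6 triethyl{[(5Z)-6-(methoxymethoxy)-2-methylhex-5-en-2-yl]oxy}silane; 7 chromium hexacarbonyl, Cr(CO)6
Product: 10 pentacarbonyl[(2Z)-1-methoxy-2-(methoxymethoxy)-6-methyl-6-(triethylsilyloxy)hept-2-en-1-ylidene]chromium, via alkenyllithium 8 (not isolated), via lithium acylchromate 9 (not isolated)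
Conditions: s-BuLi, THF, −78 → −50 °C; Cr(CO)6, Et2O, −78 °C → rt; Me3OBF4, CH2Cl2, 0 °C
Reagents that add atoms: trimethyloxonium tetrafluoroborate, C[O+](C)C.F[B-](F)(F)F
Why: The acetal oxygen directs lithiation to the vinylic carbon α to oxygen of the cis enol ether, as in the α-lithiation of cyclic enol ethers. Addition of the alkenyllithium to a CO ligand and O-methylation of the acylchromate is the Fischer carbene synthesis. The vinylic C–Li bond is configurationally stable, so the chain stays trans to the new carbene carbon.

Step 5
Reactants: 11 1-(2,4,6-trihydroxyphenyl)ethan-1-one (2',4',6'-trihydroxyacetophenone)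
Product: 12 1-[2,4-bis(benzyloxy)-6-hydroxyphenyl]ethan-1-one
Conditions: BnBr (2.1 equiv), K2CO3, DMF, rt
Reagents that add atoms: benzyl bromide, BrCc1ccccc1
Why: Williamson etherification; the hydroxyl hydrogen-bonded to the ketone is the least nucleophilic, so two equivalents of halide should alkylate the other two and leave the one needed for ring closure.

Step 6
Reactants: 12 1-[2,4-bis(benzyloxy)-6-hydroxyphenyl]ethan-1-one
Product: 13 (2E)-1-[2,4-bis(benzyloxy)-6-hydroxyphenyl]-3-(dimethylamino)prop-2-en-1-one
Conditions: Me2NCH(OMe)2, toluene, 95 °C
Reagents that add atoms: N,N-dimethylformamide dimethyl acetal, COC(OC)N(C)C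
Why: Condensation of the methyl ketone with an amide acetal gives the enaminone and supplies the carbon that becomes C2; the push–pull alkene adopts the (E) geometry.

Step 7
Reactants: 13 (2E)-1-[2,4-bis(benzyloxy)-6-hydroxyphenyl]-3-(dimethylamino)prop-2-en-1-one
Product: 14 5,7-bis(benzyloxy)-3-iodo-4H-chromen-4-one
Conditions: I2, CHCl3, rt; aq. Na2S2O3
Reagents that add atoms: iodine, II
Why: Iodine attacks the nucleophilic α-carbon of the enaminone, the phenol oxygen adds to the resulting iminium carbon, and loss of dimethylamine gives the 3-iodochromone (iodocyclisation of a 2-hydroxyaryl enaminone).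

Step 8
Reactants: 14 5,7-bis(benzyloxy)-3-iodo-4H-chromen-4-one; 15 ethynyltrimethylsilane
Product: 16 5,7-bis(benzyloxy)-3-[(trimethylsilyl)ethynyl]-4H-chromen-4-one
Conditions: PdCl2(PPh3)2 (cat.), CuI (cat.), Et3N, THF, rt → 40 °C
Reagents that add atoms: none
Why: Sonogashira coupling; the C3–I bond of the vinylogous ester adds readily to zerovalent palladium, and a tertiary amine is used because it cannot open ring C by conjugate addition at C2.

Step 9
Reactants: 16 5,7-bis(benzyloxy)-3-[(trimethylsilyl)ethynyl]-4H-chromen-4-one
Product: 17 5,7-bis(benzyloxy)-3-ethynyl-4H-chromen-4-one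
Conditions: Bu4NF, AcOH, THF, 0 °C
Reagents that add atoms: none
Why: Fluoride-induced cleavage of the C(sp)–Si bond; buffering with acetic acid keeps the medium non-basic so that C2 of the chromone is not attacked.

Step 10
Reactants: 10 pentacarbonyl[(2Z)-1-methoxy-2-(methoxymethoxy)-6-methyl-6-(triethylsilyloxy)hept-2-en-1-ylidene]chromium; 17 5,7-bis(benzyloxy)-3-ethynyl-4H-chromen-4-one
Product: 19 5,7-bis(benzyloxy)-3-{2-hydroxy-5-methoxy-4-(methoxymethoxy)-3-[3-methyl-3-(triethylsilyloxy)butyl]phenyl}-4H-chromen-4-one, via arene tricarbonylchromium complex 18 (not isolated)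
Conditions: THF (degassed), 50 °C, Ar; then air, Et2O, rt
Reagents that add atoms: none
Why: Thermal loss of one CO ligand from 10 opens a site for the alkyne, which inserts into the Cr=C bond to give a vinylcarbene; CO insertion then gives a chromium-bound dienylketene whose six-electron electrocyclisation closes the carbocyclic ring B, and tautomerisation of the cyclohexadienone gives the phenol as its Cr(CO)3 complex 18, from which air removes the metal. This is the Dötz benzannulation of an alkenyl(alkoxy)carbene complex with a terminal alkyne; the closest precedents are complexes made from α-lithiated cyclic enol ethers, which carry the same α-oxygen substituent. The carbene carbon becomes C5' with its methoxyl, C2 and C3 of the heptenylidene become C4' and C3', the inserted CO becomes C2' with the free hydroxyl, and the alkyne carbons become C6' and C1'. No stereocentre is formed and the alkene geometry of 10 disappears on aromatisation, so only regiochemistry and chemoselectivity matter. The regiochemistry rests on the steric bias of a terminal alkyne: its unsubstituted carbon bonds to the carbene carbon, so the chromonyl group ends up next to the new hydroxyl. Phenol formation should be favoured over cyclobutenone, furan or five-membered-ring products because an alkenyl complex with hydrogen on its β-carbon cyclises and tautomerises readily, and a donor solvent such as THF supports CO insertion. The conditions are neutral, so the benzyl, methoxymethyl and triethylsilyl groups and the electrophilic C2 of the chromone should not be touched.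

Step 11
Reactants: 19 5,7-bis(benzyloxy)-3-{2-hydroxy-5-methoxy-4-(methoxymethoxy)-3-[3-methyl-3-(triethylsilyloxy)butyl]phenyl}-4H-chromen-4-one
Product: 20 5,7-bis(benzyloxy)-3-[2,4-dihydroxy-3-(3-hydroxy-3-methylbutyl)-5-methoxyphenyl]-4H-chromen-4-one
Conditions: HCl (ca. 0.5 M, from AcCl) in MeOH–THF, 0 °C → rt; NaHCO3
Reagents that add atoms: none
Why: Acid-catalysed methanolysis of an aryl methoxymethyl acetal and of a triethylsilyl ether; both cleave under dilute acid at or below room temperature, where a tertiary alcohol should not yet ionise and benzyl ethers are stable.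

Step 12
Reactants: 20 5,7-bis(benzyloxy)-3-[2,4-dihydroxy-3-(3-hydroxy-3-methylbutyl)-5-methoxyphenyl]-4H-chromen-4-one
Product: 21 5,7-dihydroxy-3-[2,4-dihydroxy-3-(3-hydroxy-3-methylbutyl)-5-methoxyphenyl]-4H-chromen-4-one
Conditions: H2 (1 atm), 10% Pd/C, EtOAc–MeOH, rt
Reagents that add atoms: none
Why: Hydrogenolysis of aryl benzyl ethers under neutral conditions; the side-chain alcohol is not benzylic, and the reaction is stopped at full debenzylation, before the slower reduction of C2=C3.

## Compound list

1 | prop-2-en-1-ol (allyl alcohol) | C=CCO | starting material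
2 | 3-(methoxymethoxy)prop-1-ene | C=CCOCOC | intermediate
3 | 2,2-dimethyloxirane | CC1(C)CO1 | starting material
4 | 1-(methoxymethoxy)allyllithium (oxygen-chelated, cis-configured allyl anion) | [Li]C(OCOC)C=C | intermediate (not isolated)
5 | (5Z)-6-(methoxymethoxy)-2-methylhex-5-en-2-ol | COCO/C=C\CCC(C)(C)O | intermediate
6 | triethyl{[(5Z)-6-(methoxymethoxy)-2-methylhex-5-en-2-yl]oxy}silane | COCO/C=C\CCC(C)(C)O[Si](CC)(CC)CC | intermediate
7 | chromium hexacarbonyl, Cr(CO)6 | O=C=[Cr](=C=O)(=C=O)(=C=O)(=C=O)=C=O | starting material
8 | [(1Z)-1-(methoxymethoxy)-5-methyl-5-(triethylsilyloxy)hex-1-en-1-yl]lithium | [Li]/C(OCOC)=C/CCC(C)(C)O[Si](CC)(CC)CC | intermediate (not isolated)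
9 | lithium pentacarbonyl[(2Z)-2-(methoxymethoxy)-6-methyl-6-(triethylsilyloxy)hept-2-enoyl]chromate | [Li+].[O-]C(=[Cr](=C=O)(=C=O)(=C=O)(=C=O)=C=O)/C(OCOC)=C/CCC(C)(C)O[Si](CC)(CC)CC | intermediate (not isolated)
10 | pentacarbonyl[(2Z)-1-methoxy-2-(methoxymethoxy)-6-methyl-6-(triethylsilyloxy)hept-2-en-1-ylidene]chromium | COC(=[Cr](=C=O)(=C=O)(=C=O)(=C=O)=C=O)/C(OCOC)=C/CCC(C)(C)O[Si](CC)(CC)CC | intermediate
11 | 1-(2,4,6-trihydroxyphenyl)ethan-1-one | CC(=O)c1c(O)cc(O)cc1O | starting material
12 | 1-[2,4-bis(benzyloxy)-6-hydroxyphenyl]ethan-1-one | CC(=O)c1c(O)cc(OCc2ccccc2)cc1OCc1ccccc1 | intermediate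
13 | (2E)-1-[2,4-bis(benzyloxy)-6-hydroxyphenyl]-3-(dimethylamino)prop-2-en-1-one | CN(C)/C=C/C(=O)c1c(O)cc(OCc2ccccc2)cc1OCc1ccccc1 | intermediate
14 | 5,7-bis(benzyloxy)-3-iodo-4H-chromen-4-one | O=c1c(I)coc2cc(OCc3ccccc3)cc(OCc3ccccc3)c12 | intermediate
15 | ethynyltrimethylsilane | C[Si](C)(C)C#C | starting material
16 | 5,7-bis(benzyloxy)-3-[(trimethylsilyl)ethynyl]-4H-chromen-4-one | C[Si](C)(C)C#Cc1coc2cc(OCc3ccccc3)cc(OCc3ccccc3)c2c1=O | intermediate
17 | 5,7-bis(benzyloxy)-3-ethynyl-4H-chromen-4-one | C#Cc1coc2cc(OCc3ccccc3)cc(OCc3ccccc3)c2c1=O | intermediate
18 | tricarbonylchromium complex of 19 (η6 on ring B) | COc1cc(-c2coc3cc(OCc4ccccc4)cc(OCc4ccccc4)c3c2=O)c(O)c(CCC(C)(C)O[Si](CC)(CC)CC)c1OCOC.O=C=[Cr](=C=O)=C=O | intermediate (not isolated)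
19 | 5,7-bis(benzyloxy)-3-{2-hydroxy-5-methoxy-4-(methoxymethoxy)-3-[3-methyl-3-(triethylsilyloxy)butyl]phenyl}-4H-chromen-4-one | COc1cc(-c2coc3cc(OCc4ccccc4)cc(OCc4ccccc4)c3c2=O)c(O)c(CCC(C)(C)O[Si](CC)(CC)CC)c1OCOC | intermediate
20 | 5,7-bis(benzyloxy)-3-[2,4-dihydroxy-3-(3-hydroxy-3-methylbutyl)-5-methoxyphenyl]-4H-chromen-4-one | COc1cc(-c2coc3cc(OCc4ccccc4)cc(OCc4ccccc4)c3c2=O)c(O)c(CCC(C)(C)O)c1O | intermediate
21 | 5,7-dihydroxy-3-[2,4-dihydroxy-3-(3-hydroxy-3-methylbutyl)-5-methoxyphenyl]-4H-chromen-4-one | COc1cc(-c2coc3cc(O)cc(O)c3c2=O)c(O)c(CCC(C)(C)O)c1O | target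

## Step count and least certain steps

Total: 12 steps. Longest linear sequence: 8 steps (steps 5 to 12, from 11 to 21). The carbene branch (steps 1 to 4) joins at step 10.

**Step 10 (key step).** The most likely failure is unproductive consumption of the alkyne. The conjugated, electron-poor ethynylchromone may oligomerise at the metal. Alternatively, after insertion, the C4 carbonyl may chelate chromium and hold the vinylcarbene back from CO insertion and ring closure, diverting it to cyclobutenone- or furan-type products. Over-oxidation of the hydroquinone monoether during removal of the metal is a lesser risk.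

The fallback sets out from 10, 15 and 14 and returns at 19. It keeps the ring-forming benzannulation but uses a simple silyl alkyne and attaches the chromone by cross-coupling. Benzannulation of 10 with 15, followed by exposure to air, would give 4-methoxy-3-(methoxymethoxy)-2-[3-methyl-3-(triethylsilyloxy)butyl]-6-(trimethylsilyl)phenol F1, with the silyl group next to the hydroxyl. Ipso-iododesilylation with N-iodosuccinimide would give 6-iodo-4-methoxy-3-(methoxymethoxy)-2-[3-methyl-3-(triethylsilyloxy)butyl]phenol F2. Miyaura borylation (PdCl2(dppf), B2pin2, KOAc) would give 4-methoxy-3-(methoxymethoxy)-2-[3-methyl-3-(triethylsilyloxy)butyl]-6-(4,4,5,5-tetramethyl-1,3,2-dioxaborolan-2-yl)phenol F3. Suzuki coupling of F3 with 14 (Pd(PPh3)4, K3PO4, DME–H2O) would give 19.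

**Step 2.** The most likely failure is alkylation at the oxygen-bearing allyl carbon instead of the remote one. The other risk is Wittig rearrangement of the allyl anion while the slow, 1,1-disubstituted epoxide is still reacting, because the anion only survives at low temperature.

The fallback sets out from 3 and returns at 6. Opening of 3 with CH2=CHCH2MgBr would give 2-methylhex-5-en-2-ol F4. Silylation (Et3SiCl, imidazole) would give triethyl[(2-methylhex-5-en-2-yl)oxy]silane F5. Hydroboration–oxidation (9-BBN; NaOH, H2O2) would give 5-methyl-5-(triethylsilyloxy)hexan-1-ol F6, and Swern oxidation would give 5-methyl-5-(triethylsilyloxy)hexanal F7. O-alkylation of F7 under enolising conditions (KH, THF; chloromethyl methyl ether) would give 6. The hard electrophile favours oxygen, and any (E) isomer would be separated because only the cis enol ether lithiates readily.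

**Step 4.** The most likely failure is deprotonation at the wrong site (the allylic CH2 or the acetal CH2) or incomplete vinylic lithiation, because a β-alkyl group slows α-metalation of an enol ether.

The fallback sets out from 6 and 7 and returns at 10; it avoids the alkenyllithium altogether. Ozonolysis of 6 (O3; PPh3) would give 4-methyl-4-(triethylsilyloxy)pentanal F8. Tin–lithium exchange on Bu3SnCH2OCH2OCH3 with n-BuLi would give [(methoxymethoxy)methyl]lithium F9. Addition of F9 to 7 and O-methylation with Me3OBF4 would give pentacarbonyl[1-methoxy-2-(methoxymethoxy)ethylidene]chromium F10. Aldol condensation of the acidic α-CH2 of F10 with F8 (Et3N, Me3SiCl, Et2O) would give 10. The chain should settle trans to the bulky carbene unit.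

**Step 11.** The most likely failure is ionisation of the tertiary alcohol under the acid. This would lead to ring closure onto O2' or O4' (dimethylchroman formation), loss of water, or capture by methanol.

The fallback sets out from 19 and returns at 20; it uses no Brønsted acid. Me3SiOTf with 2,2'-bipyridyl in CH2Cl2 at 0 °C, then water, would remove only the aryl acetal and give 5,7-bis(benzyloxy)-3-{2,4-dihydroxy-5-methoxy-3-[3-methyl-3-(triethylsilyloxy)butyl]phenyl}-4H-chromen-4-one F11. Buffered fluoride (Bu4NF, AcOH, THF) would then remove the silyl group and give 20.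

## Further compounds

F1 | step 10 | 4-methoxy-3-(methoxymethoxy)-2-[3-methyl-3-(triethylsilyloxy)butyl]-6-(trimethylsilyl)phenol | COc1cc([Si](C)(C)C)c(O)c(CCC(C)(C)O[Si](CC)(CC)CC)c1OCOC
F2 | step 10 | 6-iodo-4-methoxy-3-(methoxymethoxy)-2-[3-methyl-3-(triethylsilyloxy)butyl]phenol | COc1cc(I)c(O)c(CCC(C)(C)O[Si](CC)(CC)CC)c1OCOC
F3 | step 10 | 4-methoxy-3-(methoxymethoxy)-2-[3-methyl-3-(triethylsilyloxy)butyl]-6-(4,4,5,5-tetramethyl-1,3,2-dioxaborolan-2-yl)phenol | COc1cc(B2OC(C)(C)C(C)(C)O2)c(O)c(CCC(C)(C)O[Si](CC)(CC)CC)c1OCOC
F4 | step 2 | 2-methylhex-5-en-2-ol | C=CCCC(C)(C)O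
F5 | step 2 | triethyl[(2-methylhex-5-en-2-yl)oxy]silane | C=CCCC(C)(C)O[Si](CC)(CC)CC
F6 | step 2 | 5-methyl-5-(triethylsilyloxy)hexan-1-ol | OCCCCC(C)(C)O[Si](CC)(CC)CC
F7 | step 2 | 5-methyl-5-(triethylsilyloxy)hexanal | O=CCCCC(C)(C)O[Si](CC)(CC)CC
F8 | step 4 | 4-methyl-4-(triethylsilyloxy)pentanal | O=CCCC(C)(C)O[Si](CC)(CC)CC
F9 | step 4 | [(methoxymethoxy)methyl]lithium | [Li]COCOC
F10 | step 4 | pentacarbonyl[1-methoxy-2-(methoxymethoxy)ethylidene]chromium | COC(COCOC)=[Cr](=C=O)(=C=O)(=C=O)(=C=O)=C=O
F11 | step 11 | 5,7-bis(benzyloxy)-3-{2,4-dihydroxy-5-methoxy-3-[3-methyl-3-(triethylsilyloxy)butyl]phenyl}-4H-chromen-4-one | COc1cc(-c2coc3cc(OCc4ccccc4)cc(OCc4ccccc4)c3c2=O)c(O)c(CCC(C)(C)O[Si](CC)(CC)CC)c1O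
A1 | alternative 1 | 5,7-bis(benzyloxy)-3-{2,4-bis(benzyloxy)-5-methoxy-3-[3-methyl-3-(triethylsilyloxy)butyl]phenyl}-4H-chromen-4-one | COc1cc(-c2coc3cc(OCc4ccccc4)cc(OCc4ccccc4)c3c2=O)c(OCc2ccccc2)c(CCC(C)(C)O[Si](CC)(CC)CC)c1OCc1ccccc1
A2 | alternative 1 | 3,5-bis(benzyloxy)-2-[2-{2,4-bis(benzyloxy)-5-methoxy-3-[3-methyl-3-(triethylsilyloxy)butyl]phenyl}-2-(triphenyl-λ5-phosphanylidene)acetyl]phenyl formate | O=COc1cc(OCc2ccccc2)cc(OCc2ccccc2)c1C(=O)C(=P(c1ccccc1)(c1ccccc1)c1ccccc1)c1cc(OC)c(OCc2ccccc2)c(CCC(C)(C)O[Si](CC)(CC)CC)c1OCc1ccccc1
A3 | alternative 2 | 3-[2,4-bis(benzyloxy)-3-(3-{[tert-butyl(dimethyl)silyl]oxy}-3-methylbutyl)-5-methoxyphenyl]-5,7-dihydroxy-4H-chromen-4-one | COc1cc(-c2coc3cc(O)cc(O)c3c2=O)c(OCc2ccccc2)c(CCC(C)(C)O[Si](C)(C)C(C)(C)C)c1OCc1ccccc1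
A4 | alternative 2 | methyl 3-{5-[2,4-bis(benzyloxy)-3-(3-{[tert-butyl(dimethyl)silyl]oxy}-3-methylbutyl)-5-methoxyphenyl]-2-methyl-4-oxo-4H-pyran-3-yl}-3-oxopropanoate | COC(=O)CC(=O)c1c(C)occ(-c2cc(OC)c(OCc3ccccc3)c(CCC(C)(C)O[Si](C)(C)C(C)(C)C)c2OCc2ccccc2)c1=O
A5 | alternative 3 | 5,7-bis(benzyloxy)-3-[2,4-bis(benzyloxy)-3-(3-{[tert-butyl(dimethyl)silyl]oxy}-3-methylbutyl)-5-methoxyphenyl]-4H-chromen-4-one | COc1cc(-c2coc3cc(OCc4ccccc4)cc(OCc4ccccc4)c3c2=O)c(OCc2ccccc2)c(CCC(C)(C)O[Si](C)(C)C(C)(C)C)c1OCc1ccccc1
A6 | alternative 3 | 3,5-bis(benzyloxy)-2-(trimethylsilyl)phenyl trifluoromethanesulfonate | C[Si](C)(C)c1c(OCc2ccccc2)cc(OCc2ccccc2)cc1OS(=O)(=O)C(F)(F)F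
A7 | alternative 3 | methyl (2Z)-2-[2,4-bis(benzyloxy)-3-(3-{[tert-butyl(dimethyl)silyl]oxy}-3-methylbutyl)-5-methoxyphenyl]-3-hydroxyprop-2-enoate | COC(=O)/C(=C\O)c1cc(OC)c(OCc2ccccc2)c(CCC(C)(C)O[Si](C)(C)C(C)(C)C)c1OCc1ccccc1
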